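The synthesis rests on disconnecting C5–C6 and C9–C10 of the cyclohexane ring. That ring carries three contiguous stereocentres, quaternary C10 (methyl C14 plus the vinyl carbon C1), C5 (bearing C4) and C6 (oxygen), in which the methyl group, C4 and O6 are all cis: the signature of an endo [4+2] adduct of an E-trisubstituted enal. A single catalytic, enantioselective Diels–Alder reaction between (E)-1-(4-methoxybenzyloxy)-3-(tert-butyldimethylsilyloxy)buta-1,3-diene and methyl (E)-2-methyl-4-oxobut-2-enoate closes the six-membered ring, makes both bonds and fixes all three centres; the C7=C8 enol silane left behind is the regiodefined entry to C11 and to the C8 and C9 oxygens.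

Key step: step 5

Remarks on the chemistry (assumptions)  
(a) Elemane numbering is used for all ring compounds: ring C10–C5–C6–C7–C8–C9; C14 is the methyl and C1=C2 the vinyl group on C10, C4(=C15)–C3 the three-carbon unit on C5, C11(=C13)–C12 the lactone carbons on C7; "methyl face" and "vinyl face" name the two ring faces by the C10 substituent they carry.  
(b) In the target the C5 side chain, O6 and O9 lie on the methyl face and C11 and O8 on the vinyl face; the butenoate is Z (angelate) and the 2-methylbutanoate centre is R, so (R)-2-methylbutanoic acid, taken as a commercial reagent, is used.  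
(c) The (S)-configured oxazaborolidinium salt is written for step 5 because the formyl C–H···O binding model leaves the Re face at C5 and C10 of the enal open; this sense is an assumption of the model, and the mirror-image catalyst is equally accessible.

Step 1  
Reactants: 1 (E)-4-methoxybut-3-en-2-one; 2 4-methoxybenzyl alcohol  
Product: 3 (E)-4-(4-methoxybenzyloxy)but-3-en-2-one  
Conditions: PPTS (5 mol %), toluene, 70 °C, reduced pressure (MeOH removed)  
Reagents that add atoms: none  
Why: Acid-catalysed vinylogous transesterification (conjugate addition of the alcohol to the protonated β-alkoxy enone, then loss of methanol) is driven by removal of methanol and should return the thermodynamically preferred E enol ether.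

Step 2  
Reactants: 3 (E)-4-(4-methoxybenzyloxy)but-3-en-2-one  
Product: 4 (E)-1-(4-methoxybenzyloxy)-3-(tert-butyldimethylsilyloxy)buta-1,3-diene  
Conditions: TBSOTf, Et3N, Et2O, 0 °C → rt  
Reagents that add atoms: tert-butyldimethylsilyl trifluoromethanesulfonate, CC(C)(C)[Si](C)(C)OS(=O)(=O)C(F)(F)F  
Why: Soft enolisation of the methyl ketone and O-silylation (silyl enol ether formation) should give the 2-silyloxydiene without disturbing the E enol ether.

Step 3  
Reactants: 5 2,2-dimethoxyacetaldehyde; 6 methyl 2-(triphenylphosphoranylidene)propanoate  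
Product: 7 methyl (E)-4,4-dimethoxy-2-methylbut-2-enoate  
Conditions: CH2Cl2, rt  
Reagents that add atoms: none  
Why: Wittig olefination with a stabilised α-methyl ylide should give the E-trisubstituted enoate (ester trans to the acetal carbon), the acetal masking the second aldehyde of glyoxal.

Step 4  
Reactants: 7 methyl (E)-4,4-dimethoxy-2-methylbut-2-enoate  
Product: 8 methyl (E)-2-methyl-4-oxobut-2-enoate  
Conditions: TsOH·H2O (cat.), acetone/H2O, rt  
Reagents that add atoms: water, O  
Why: Acid-catalysed acetal hydrolysis frees the enal, and the E double bond, conjugated to two carbonyl groups, should not isomerise at room temperature.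

Step 5  
Reactants: 4 (E)-1-(4-methoxybenzyloxy)-3-(tert-butyldimethylsilyloxy)buta-1,3-diene; 8 methyl (E)-2-methyl-4-oxobut-2-enoate  
Product: 9 methyl (1R,5R,6S)-3-(tert-butyldimethylsilyloxy)-6-formyl-5-(4-methoxybenzyloxy)-1-methylcyclohex-3-ene-1-carboxylate  
Conditions: (S)-3,3-diphenyl-1-(o-tolyl)tetrahydro-1H,3H-pyrrolo[1,2-c][1,3,2]oxazaborole activated with HNTf2 (20 mol %), CH2Cl2, −78 → −40 °C; Et3N quench  
Reagents that add atoms: none  
Why: The protonated oxazaborolidine binds the formyl oxygen of 8 and lowers the LUMO of the C=C bond, so that a concerted but asynchronous [4+2] addition begins with bonding of the diene CH2 terminus to C10 (β to the bound formyl) and ends with C6–C5 bonding; the closest known reaction type is the oxazaborolidinium-catalysed endo Diels–Alder reaction of 2-silyloxy- and 1-alkoxy-3-silyloxydienes with α,β-unsaturated aldehydes. The cyclohexene ring is closed by an intermolecular suprafacial–suprafacial cycloaddition in which both ring bonds (C9–C10 and C5–C6) form in the same step. The C10/C5 relationship (methyl cis to formyl) is fixed by the E geometry of 8, the C5/C6 relationship (formyl cis to the benzyloxy group) by the endo orientation of the bound formyl group toward the (E)-alkoxydiene, and the absolute configuration by the catalyst, whose aryl group covers one face of the s-trans enal so that the diene should add to the Re face at C5 and C10. Regioselectivity is secured by the matched polarisation of the diene (nucleophilic at CH2 through the 3-silyloxy and 1-alkoxy groups) and the formyl-activated enal, endo selectivity by the coordinated aldehyde, and selectivity for C=C over C=O by the additional ester activation of the alkene and the low temperature.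

Step 6  
Reactants: 9 Diels–Alder adduct; 10 tributyl[(methoxymethoxy)methyl]stannane  
Product: 12 C4 carbinol (formyl group of 9 converted to CH(OH)CH2OCH2OCH3; both C4 epimers), via (methoxymethoxy)methyllithium 11 (not isolated)  
Conditions: 10, n-BuLi, THF, −78 °C; then 9, −78 °C; NH4Cl (aq) at −78 °C  
Reagents that add atoms: none  
Why: Tin–lithium exchange gives the α-alkoxyorganolithium 11, which should add 1,2 to the aldehyde at −78 °C faster than it deprotonates C5 or attacks the hindered C10 ester; the new C4 carbinol centre forms as an epimer mixture that is erased in step 7.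

Step 7  
Reactants: 12 C4 carbinol  
Product: 13 C4 ketone [C5 substituent C(=O)CH2OCH2OCH3]  
Conditions: DMP, NaHCO3, CH2Cl2, 0 °C → rt  
Reagents that add atoms: none  
Why: Dess–Martin oxidation of the secondary alcohol under buffered, non-basic conditions should give the α-alkoxy ketone without enolising C5 (a β-alkoxy ketone) or hydrolysing the enol silane.

Step 8  
Reactants: 13 C4 ketone  
Product: 14 methyl ester bearing the C5 3-(methoxymethoxy)prop-1-en-2-yl group  
Conditions: Ph3PCH3Br, KOtBu, THF, −78 → 0 °C  
Reagents that add atoms: methyltriphenylphosphonium bromide, C[P+](c1ccccc1)(c1ccccc1)c1ccccc1.[Br-]  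
Why: Wittig methylenation: the electrophilic α-alkoxy ketone should be captured by the ylide at low temperature faster than it is enolised, so the C5 configuration and O6 are kept, and the hindered ester is inert.

Step 9  
Reactants: 14 C4(15)-methylidene methyl ester  
Product: 15 C10 hydroxymethyl compound  
Conditions: LiAlH4, Et2O, 0 °C; NaOH (aq) work-up  
Reagents that add atoms: none  
Why: Hydride reduction of the neopentyl ester gives the primary alcohol, while the ethers, the alkene and the enol silane are inert to LiAlH4.

Step 10  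
Reactants: 15 C10 hydroxymethyl compound  
Product: 16 C10 carbaldehyde  
Conditions: DMP, NaHCO3, CH2Cl2, 0 °C → rt  
Reagents that add atoms: none  
Why: Dess–Martin oxidation gives the aldehyde on the quaternary carbon, which has no α-hydrogen and cannot epimerise.

Step 11  
Reactants: 16 C10 carbaldehyde  
Product: 17 C10-vinyl enol silane  
Conditions: Ph3PCH3Br, KOtBu, THF, 0 °C → rt  
Reagents that add atoms: methyltriphenylphosphonium bromide, C[P+](c1ccccc1)(c1ccccc1)c1ccccc1.[Br-]  
Why: Wittig methylenation of the non-enolisable aldehyde installs C1=C2 without touching a stereocentre, and the resulting trans-1,2-dialkenylcyclohexane is the stable side of the Cope equilibrium at the temperatures used later.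

Step 12  
Reactants: 17 C10-vinyl enol silane; 18 tert-butyl bromoacetate  
Product: 20 C8 ketone carrying CH2CO2tBu at C7 on the vinyl face, via TAS enolate 19 (not isolated)  
Conditions: TASF [(Me2N)3S+ Me3SiF2−], THF, −78 → −30 °C (18 present from the start)  
Reagents that add atoms: none  
Why: Fluoride-triggered regiospecific enolate alkylation of a silyl enol ether: desilylation generates the C7–C8 enolate 19 in the presence of the reactive α-bromo ester, which is expected to alkylate C7 anti to the neighbouring C6 ether (side chain on the vinyl face, trans to O6) faster than the enolate can expel the C6 alkoxide at low temperature.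

Step 13  
Reactants: 20 C8 ketone  
Product: 22 C8 enol triflate (C8=C9), via lithium enolate 21 (not isolated)  
Conditions: LiN(iPr)2 (LDA), THF, −78 °C; then N-(5-chloropyridin-2-yl)bis(trifluoromethanesulfonyl)imide (Comins' reagent), −78 °C  
Reagents that add atoms: N-(5-chloropyridin-2-yl)bis(trifluoromethanesulfonyl)imide, O=S(=O)(N(c1ccc(Cl)cn1)S(=O)(=O)C(F)(F)F)C(F)(F)F  
Why: Kinetic enolisation with a bulky lithium amide is expected to remove a proton from the C9 methylene and not from the C7 methine, and enolate 21 is O-sulfonylated at −78 °C before it can equilibrate (enol triflate formation), so no stereocentre is formed and C7 is untouched.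

Step 14  
Reactants: 22 C8 enol triflate  
Product: 23 8,9-alkene tert-butyl ester  
Conditions: Pd(OAc)2 (5 mol %), PPh3, HCO2H, Bu3N, DMF, 60 °C  
Reagents that add atoms: none  
Why: Palladium-catalysed formate reduction of an enol triflate (oxidative addition to zerovalent palladium, decarboxylation of formate to the hydride, reductive elimination) replaces C–O by C–H and leaves the C8=C9 alkene, the allylic ethers, the ester and all stereocentres in place.

Step 15  
Reactants: 23 8,9-alkene tert-butyl ester  
Product: 27 tert-butyl acrylate (C11=C13), via lithium ester enolate 24 (not isolated), via Mannich base 25 (not isolated), via trimethylammonium iodide 26 (not isolated)  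
Conditions: LDA, THF, −78 °C; CH2=NMe2+ I−, −78 → 0 °C; MeI, rt; then NaHCO3 (aq)  
Reagents that add atoms: N,N-dimethylmethyleneiminium iodide (Eschenmoser's salt), C=[N+](C)C.[I-]  
Why: α-Methylenation of the ester through a Mannich reaction: enolate 24 is aminomethylated, amine 25 is quaternised and ammonium salt 26 undergoes E1cB elimination with bicarbonate, a base too weak to move the new C11=C13 bond into conjugation through C7; the C11 centre of 25 and 26 is lost on elimination.

Step 16  
Reactants: 27 tert-butyl acrylate  
Product: 28 C6 alcohol  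
Conditions: DDQ, CH2Cl2/pH 7 buffer, 0 °C  
Reagents that add atoms: none  
Why: Oxidative removal of the p-methoxybenzyl ether with DDQ (hydride abstraction to the benzylic oxocarbenium ion, then hydrolysis) is selective for the electron-rich arene, and C6 keeps its configuration because the C6–O bond is not broken.

Step 17  
Reactants: 28 C6 alcohol  
Product: 29 8,9-epoxy alcohol (epoxide on the methyl face)  
Conditions: VO(acac)2 (5 mol %), t-BuOOH (decane), toluene, rt  
Reagents that add atoms: tert-butyl hydroperoxide, CC(C)(C)OO  
Why: Hydroxyl-directed vanadium-catalysed epoxidation of a homoallylic cyclohexenol: the vanadate ester of the pseudoaxial C6 hydroxyl should deliver the peroxide oxygen to C8=C9 on its own (methyl) face, as in cyclohex-3-en-1-ol, which sets C8 and C9; the acrylate alkene is too electron-poor and the C10 vinyl group out of reach, while the C4(15) methylidene, although also homoallylic to O6, is the poorer partner because of its electron-withdrawing allylic ether oxygen.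

Step 18  
Reactants: 29 8,9-epoxy alcohol; 30 angelic acid  
Product: 32 epoxy angelate, via angelic 2,4,6-trichlorobenzoic anhydride 31 (not isolated)  
Conditions: 30, 2,4,6-trichlorobenzoyl chloride, Et3N, toluene, rt; then 29, 75 °C  
Reagents that add atoms: none  
Why: Esterification of the hindered C6 alcohol through the preformed mixed anhydride 31 (Yamaguchi-type acylation run without DMAP) should transfer the angeloyl group without Z to E isomerisation and with retention at C6, the amine-buffered medium leaving the epoxide and the tert-butyl ester intact.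

Step 19  
Reactants: 32 epoxy angelate  
Product: 33 hydroxy lactone (12,8-olide with free C9 hydroxyl)  
Conditions: CSA (10 mol %), CH2Cl2, 0 °C → rt  
Reagents that add atoms: none  
Why: Acid-catalysed intramolecular epoxide opening by the ester carbonyl oxygen, 5-exo at C8 with inversion and loss of isobutene, gives the cis-fused γ-lactone with O8 on the vinyl face (the face of C11) and leaves the former epoxide oxygen as the C9 hydroxyl on the methyl face, so the trans C8/C9 relationship follows from the anti opening.

Step 20  
Reactants: 33 hydroxy lactone; 34 (R)-2-methylbutanoic acid  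
Product: 35 MOM-protected diester  
Conditions: DCC, DMAP (cat.), CH2Cl2, 0 °C → rt  
Reagents that add atoms: none  
Why: Steglich esterification acylates the only free hydroxyl (C9) with retention, and the α-stereocentre of the acid, which carries no activating heteroatom, is expected to survive acyl transfer at or below room temperature.

Step 21  
Reactants: 35 MOM-protected diester  
Product: 37 C3 allylic alcohol, via bromomethyl ether 36 (not isolated)  
Conditions: Me2BBr, CH2Cl2, −78 °C; then NaHCO3 (aq)/THF  
Reagents that add atoms: none  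
Why: Lewis-acid cleavage of the methoxymethyl ether: boron coordinates the acetal oxygen and bromide gives the bromomethyl ether 36, which is hydrolysed on the bicarbonate work-up, and at −78 °C the esters, the α-methylene lactone and the alkenes should not be attacked.

Step 22  
Reactants: 37 C3 allylic alcohol  
Product: 38 CNP0295282.1 (target)  
Conditions: DMP, NaHCO3, CH2Cl2, 0 °C  
Reagents that add atoms: none  
Why: Dess–Martin oxidation of the primary allylic alcohol under bicarbonate buffering gives the 2-substituted acrolein under neutral conditions that tolerate the angelate, the α-methylene lactone and the C5 centre, which is only vinylogously related to the new aldehyde.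

Compound list  
1 | (E)-4-methoxybut-3-en-2-one | CO/C=C/C(C)=O | starting material  
2 | 4-methoxybenzyl alcohol | COc1ccc(CO)cc1 | starting material  
3 | (E)-4-(4-methoxybenzyloxy)but-3-en-2-one | CC(=O)/C=C/OCc1ccc(OC)cc1 | intermediate  
4 | (E)-1-(4-methoxybenzyloxy)-3-(tert-butyldimethylsilyloxy)buta-1,3-diene | C=C(O[Si](C)(C)C(C)(C)C)/C=C/OCc1ccc(OC)cc1 | intermediate  
5 | 2,2-dimethoxyacetaldehyde | COC(OC)C=O | starting material  
6 | methyl 2-(triphenylphosphoranylidene)propanoate | COC(=O)C(C)=P(c1ccccc1)(c1ccccc1)c1ccccc1 | starting material  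
7 | methyl (E)-4,4-dimethoxy-2-methylbut-2-enoate | COC(OC)/C=C(\C)C(=O)OC | intermediate  
8 | methyl (E)-2-methyl-4-oxobut-2-enoate | O=C/C=C(\C)C(=O)OC | intermediate  
9 | methyl (1R,5R,6S)-3-(tert-butyldimethylsilyloxy)-6-formyl-5-(4-methoxybenzyloxy)-1-methylcyclohex-3-ene-1-carboxylate (C10 ester on the vinyl face; C14 methyl, C5 formyl and O6 on the methyl face; C7=C8 enol silane) | COC(=O)[C@@]1(C)[C@H](C=O)[C@H](OCc2ccc(OC)cc2)C=C(O[Si](C)(C)C(C)(C)C)C1 | intermediate  
10 | tributyl[(methoxymethoxy)methyl]stannane | CCCC[Sn](CCCC)(CCCC)COCOC | starting material  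
11 | (methoxymethoxy)methyllithium | [Li]COCOC | intermediate  
12 | methyl 3-(tert-butyldimethylsilyloxy)-6-[1-hydroxy-2-(methoxymethoxy)ethyl]-5-(4-methoxybenzyloxy)-1-methylcyclohex-3-ene-1-carboxylate (ring centres as in 9; both C4 carbinol epimers) | COC(=O)[C@@]1(C)[C@H](C(O)COCOC)[C@H](OCc2ccc(OC)cc2)C=C(O[Si](C)(C)C(C)(C)C)C1 | intermediate  
13 | methyl 3-(tert-butyldimethylsilyloxy)-6-[(methoxymethoxy)acetyl]-5-(4-methoxybenzyloxy)-1-methylcyclohex-3-ene-1-carboxylate (ring centres as in 9) | COC(=O)[C@@]1(C)[C@H](C(=O)COCOC)[C@H](OCc2ccc(OC)cc2)C=C(O[Si](C)(C)C(C)(C)C)C1 | intermediate  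
14 | methyl 3-(tert-butyldimethylsilyloxy)-6-[3-(methoxymethoxy)prop-1-en-2-yl]-5-(4-methoxybenzyloxy)-1-methylcyclohex-3-ene-1-carboxylate (ring centres as in 9) | COC(=O)[C@@]1(C)[C@H](C(=C)COCOC)[C@H](OCc2ccc(OC)cc2)C=C(O[Si](C)(C)C(C)(C)C)C1 | intermediate  
15 | primary alcohol from 14 (C10 CH2OH on the vinyl face; other groups as in 14) | OC[C@@]1(C)[C@H](C(=C)COCOC)[C@H](OCc2ccc(OC)cc2)C=C(O[Si](C)(C)C(C)(C)C)C1 | intermediate  
16 | C10 carbaldehyde (CHO on the vinyl face; other groups as in 14) | O=C[C@@]1(C)[C@H](C(=C)COCOC)[C@H](OCc2ccc(OC)cc2)C=C(O[Si](C)(C)C(C)(C)C)C1 | intermediate  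
17 | C10-vinyl enol silane: C10 vinyl and methyl, C5 3-(methoxymethoxy)prop-1-en-2-yl and C6 4-methoxybenzyloxy on the methyl face, C7=C8 tert-butyldimethylsilyl enol ether | C=C[C@@]1(C)[C@H](C(=C)COCOC)[C@H](OCc2ccc(OC)cc2)C=C(O[Si](C)(C)C(C)(C)C)C1 | intermediate  
18 | tert-butyl bromoacetate | CC(C)(C)OC(=O)CBr | starting material  
19 | tris(dimethylamino)sulfonium C7–C8 enolate of 17 | C=C[C@@]1(C)[C@H](C(=C)COCOC)[C@H](OCc2ccc(OC)cc2)C=C([O-])C1.CN(C)[S+](N(C)C)N(C)C | intermediate  
20 | C8 ketone with tert-butoxycarbonylmethyl at C7 on the vinyl face (trans to O6); C5, C6, C10 as in 17 | C=C[C@@]1(C)[C@H](C(=C)COCOC)[C@H](OCc2ccc(OC)cc2)[C@@H](CC(=O)OC(C)(C)C)C(=O)C1 | intermediate  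
21 | lithium C8–C9 enolate of 20 | C=C[C@@]1(C)[C@H](C(=C)COCOC)[C@H](OCc2ccc(OC)cc2)[C@@H](CC(=O)OC(C)(C)C)C([O-])=C1.[Li+] | intermediate  
22 | C8 enol triflate (C8=C9) of 20 | C=C[C@@]1(C)[C@H](C(=C)COCOC)[C@H](OCc2ccc(OC)cc2)[C@@H](CC(=O)OC(C)(C)C)C(OS(=O)(=O)C(F)(F)F)=C1 | intermediate  
23 | 8,9-alkene with C7 CH2CO2tBu (stereocentres as in 20) | C=C[C@@]1(C)[C@H](C(=C)COCOC)[C@H](OCc2ccc(OC)cc2)[C@@H](CC(=O)OC(C)(C)C)C=C1 | intermediate  
24 | lithium ester enolate of 23 | C=C[C@@]1(C)[C@H](C(=C)COCOC)[C@H](OCc2ccc(OC)cc2)[C@@H](C=C([O-])OC(C)(C)C)C=C1.[Li+] | intermediate  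
25 | Mannich base: C11 carries CH2NMe2 (C11 epimers) | C=C[C@@]1(C)[C@H](C(=C)COCOC)[C@H](OCc2ccc(OC)cc2)[C@@H](C(CN(C)C)C(=O)OC(C)(C)C)C=C1 | intermediate  
26 | trimethylammonium iodide of 25 | C=C[C@@]1(C)[C@H](C(=C)COCOC)[C@H](OCc2ccc(OC)cc2)[C@@H](C(C[N+](C)(C)C)C(=O)OC(C)(C)C)C=C1.[I-] | intermediate  
27 | tert-butyl 2-substituted acrylate (C11=C13) with C6 4-methoxybenzyl ether and C8=C9 alkene | C=C[C@@]1(C)[C@H](C(=C)COCOC)[C@H](OCc2ccc(OC)cc2)[C@@H](C(=C)C(=O)OC(C)(C)C)C=C1 | intermediate  
28 | C6 alcohol (hydroxyl on the methyl face) | C=C[C@@]1(C)[C@H](C(=C)COCOC)[C@H](O)[C@@H](C(=C)C(=O)OC(C)(C)C)C=C1 | intermediate  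
29 | 8,9-epoxy alcohol (epoxide oxygen on the methyl face, cis to the C6 hydroxyl) | C=C[C@@]1(C)[C@H](C(=C)COCOC)[C@H](O)[C@@H](C(=C)C(=O)OC(C)(C)C)[C@@H]2O[C@H]12 | intermediate  
30 | angelic acid [(Z)-2-methylbut-2-enoic acid] | C/C=C(/C)C(=O)O | starting material  
31 | angelic 2,4,6-trichlorobenzoic anhydride | C/C=C(/C)C(=O)OC(=O)c1c(Cl)cc(Cl)cc1Cl | intermediate  
32 | epoxy angelate (C6 angeloyloxy, 8,9-epoxide, tert-butyl acrylate) | C=C[C@@]1(C)[C@H](C(=C)COCOC)[C@H](OC(=O)/C(C)=C\C)[C@@H](C(=C)C(=O)OC(C)(C)C)[C@@H]2O[C@H]12 | intermediate  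
33 | hydroxy lactone: cis-fused α-methylene 12,8-olide (O8 and C11 on the vinyl face), C9 hydroxyl on the methyl face, C6 angelate, C3 MOM ether | C=C[C@@]1(C)[C@H](C(=C)COCOC)[C@H](OC(=O)/C(C)=C\C)[C@H]2C(=C)C(=O)O[C@H]2[C@@H]1O | intermediate  
34 | (R)-2-methylbutanoic acid | CC[C@@H](C)C(=O)O | starting material  
35 | MOM-protected diester (C9 (R)-2-methylbutanoate, C6 angelate) | C=C[C@@]1(C)[C@H](C(=C)COCOC)[C@H](OC(=O)/C(C)=C\C)[C@H]2C(=C)C(=O)O[C@H]2[C@@H]1OC(=O)[C@H](C)CC | intermediate  
36 | C3 bromomethyl ether of 37 | C=C[C@@]1(C)[C@H](C(=C)COCBr)[C@H](OC(=O)/C(C)=C\C)[C@H]2C(=C)C(=O)O[C@H]2[C@@H]1OC(=O)[C@H](C)CC | intermediate  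
37 | C3 allylic alcohol | C=C[C@@]1(C)[C@H](C(=C)CO)[C@H](OC(=O)/C(C)=C\C)[C@H]2C(=C)C(=O)O[C@H]2[C@@H]1OC(=O)[C@H](C)CC | intermediate  
38 | CNP0295282.1: (5R,6S,7R,8R,9R,10S)-6-[(Z)-2-methylbut-2-enoyloxy]-9-[(2R)-2-methylbutanoyloxy]-3-oxoelema-1,4(15),11(13)-trien-12,8-olide | C=C[C@@]1(C)[C@H](C(=C)C=O)[C@H](OC(=O)/C(C)=C\C)[C@H]2C(=C)C(=O)O[C@H]2[C@@H]1OC(=O)[C@H](C)CC | target  

Total step count: 22 steps.  
Longest linear sequence: 20 steps (1 → 3 → 4 → 9 → … → 38; the branch from 5 is equally long).

Steps most likely to fail

Step 5. What may go wrong: reaction at the Lewis-acid-bound formyl group (hetero-Diels–Alder or Mukaiyama-type addition) in place of the C=C bond, acid-induced decomposition of the diene, or low enantioface discrimination with this trisubstituted, doubly activated enal. The fallback sets out from 4 and 8 and returns at 9. The cycloaddition is run thermally without any Lewis acid (toluene, 40–60 °C), conditions under which 1-alkoxy-3-silyloxydienes are known to add to the C=C bond of enals, to give the racemic adduct F1. The aldehyde is then resolved as its aminals with (1S,2S)-N,N'-dimethyl-1,2-diphenylethane-1,2-diamine (4 Å molecular sieves, Et2O, rt). The two diastereomers, the aminal of 9 F2 and the aminal of the enantiomer of 9 F3, are separated by chromatography. F2 is hydrolysed (dilute aqueous HCl/Et2O, 0 °C, short contact) to 9, with recovery of the diamine.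

Step 12. What may go wrong: β-elimination of the C6 alkoxide from the C7 enolate (loss of the O6 centre through an E1cB pathway), or proton transfer between enolate and product leading to over-alkylation. The fallback sets out from 17 and returns at 20; it makes no new compound (F0). The enol silane itself is alkylated by a radical: 18, Ir(ppy)3 [tris(2-phenylpyridinato)iridium, 1 mol %], 2,6-lutidine, DMF, blue light, rt. The electrophilic ester-substituted radical should add to C7 of the electron-rich enol silane anti to O6, and the α-silyloxy radical is oxidised and desilylated to ketone 20. No enolate is ever present; the precedent is the known visible-light alkylation of silyl enol ethers with α-bromo carbonyl compounds.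

Step 17. What may go wrong: competing hydroxyl-directed epoxidation of the C4(15) methylidene, which is also homoallylic to O6, or slow reaction if the conformer with a pseudoaxial C6 hydroxyl is poorly populated. The fallback sets out from 28 and returns at 33. The two ring oxygens are introduced by halolactonisation and radical oxygenation in place of epoxidation. Alcohol 28 is angeloylated as in step 18 to the angelate F4. The tert-butyl ester is cleaved (TFA, CH2Cl2, 0 °C) to the acrylic acid F5. Iodolactonisation (I2, NaHCO3, MeCN, 0 °C), which can engage only C8=C9, should give the cis-fused iodolactone F6 with iodine on the methyl face of C9. Radical exchange of iodine for oxygen (Bu3SnH, air, toluene, rt, then PPh3) is expected to place the C9 hydroxyl anti to the lactone oxygen, which is hydroxy lactone 33.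

Further compounds  
F1 | step 5 | racemic Diels–Alder adduct (9 and its enantiomer, 1:1) | COC(=O)[C@@]1(C)[C@H](C=O)[C@H](OCc2ccc(OC)cc2)C=C(O[Si](C)(C)C(C)(C)C)C1.COC(=O)[C@]1(C)[C@@H](C=O)[C@@H](OCc2ccc(OC)cc2)C=C(O[Si](C)(C)C(C)(C)C)C1  
F2 | step 5 | (4S,5S)-1,3-dimethyl-4,5-diphenylimidazolidin-2-yl aminal of 9 | COC(=O)[C@@]1(C)[C@H](C2N(C)[C@@H](c3ccccc3)[C@H](c3ccccc3)N2C)[C@H](OCc2ccc(OC)cc2)C=C(O[Si](C)(C)C(C)(C)C)C1  
F3 | step 5 | (4S,5S)-1,3-dimethyl-4,5-diphenylimidazolidin-2-yl aminal of the enantiomer of 9 | COC(=O)[C@]1(C)[C@@H](C2N(C)[C@@H](c3ccccc3)[C@H](c3ccccc3)N2C)[C@@H](OCc2ccc(OC)cc2)C=C(O[Si](C)(C)C(C)(C)C)C1  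
F0 | step 12 | none | none  
F4 | step 17 | C6 angelate of 28 (8,9-alkene, tert-butyl acrylate) | C=C[C@@]1(C)[C@H](C(=C)COCOC)[C@H](OC(=O)/C(C)=C\C)[C@@H](C(=C)C(=O)OC(C)(C)C)C=C1  
F5 | step 17 | acrylic acid from F4 | C=C[C@@]1(C)[C@H](C(=C)COCOC)[C@H](OC(=O)/C(C)=C\C)[C@@H](C(=C)C(=O)O)C=C1  
F6 | step 17 | cis-fused α-methylene iodolactone (C9 iodide on the methyl face) | C=C[C@@]1(C)[C@H](C(=C)COCOC)[C@H](OC(=O)/C(C)=C\C)[C@H]2C(=C)C(=O)O[C@H]2[C@@H]1I  
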